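(The readings were computed with constants of no real substance, noise included.)

Which of south-west and west ends with the larger excess of left-handed product over right-handed product? You take over two flasks that differ in their reagent charge.

| flask | left-handed substrate | right-handed substrate | reagent | free catalyst | impurity | remark | time |
|---|---|---|---|---|---|---|---|
| noon | 0.014 M | 0.014 M | 0.0168 M | 1.4 mM | 0.13 mM | run made earlier |  |
| winter | 0.028 M | 0.028 M | 0.0168 M | 1.4 mM | 0.19 mM | run made earlier |  |
| south-west | 0.014 M | 0.014 M | 0.0168 M | 1.4 mM | 0.19 mM |  | 10 d |
| west | 0.014 M | 0.014 M | 0.00800 M | 1.4 mM | 0.19 mM |  | 10 d |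

- noon (time / d: left-handed product / %, right-handed product / %): 0.250: 0.3, 0; 0.417: 0.3, 0.1; 0.625: 1.4, 0.4; 1.04: 1.2, 1.2; 1.67: 2.6, 1.6; 2.50: 2.6, 2.6; 4.00: 4.5, 3.6
- winter (time / d: left-handed product / %, right-handed product / %): 0.250: 0.7, 0; 0.417: 0.6, 0.5; 0.625: 0.3, 0.5; 1.04: 0.3, 0.7; 1.67: 1.1, 0.9; 2.50: 1.7, 1.2; 4.00: 3.0, 1.7

(each reading ± 0.3 percentage points)

- free catalyst is single-handed; left-handed substrate and right-handed substrate are mirror images of each other, charged as a racemate, each of them at the stated concentration
- an excess is the difference of the two amounts in percent of their sum
- an excess is below zero if the other one leads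

1. which one finishes higher in excess of left-handed product over right-handed product in the product ("neither" within 2 percentage points) (south-west / west / neither)
2. excess of left-handed product over right-handed product in the product at the end, south-west
3. excess of left-handed product over right-handed product in the product at the end, west

At 4.00 d the noon run holds 2.27 mM of product. The winter run holds 2.63 mM, though it was charged with 0.028 M of each substrate instead of 0.014 M, and with 0.19 mM of impurity instead of 0.13 mM, so two settings differ; as a working assumption I drop substrate from the rate. Both runs had the same reagent charge, so I only assume the rate follows the reagent, and I call w the product made per day per unit of reagent charged, a pseudo-first-order constant, here read off the last noon readings: 0.0338 d⁻¹.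

Over 10 d in south-west, w gives 5.67 mM. That first answer takes a third of the reagent, so I put the mean reagent back in and go round again. This gives 4.71 mM, or 16.8% of the substrates charged.

Leave the reagent alone if you are after excess. I assume both hands consume it at the same order, so I expect neither flask to lead. The last noon reading gives 11.1%, with a scatter of 0.3 percentage points on each reading.

The forecast says neither, with 13.5% for south-west and 14% for west, and for south-west it expects “about 6 mM (about 20% of substrate)”. My second round for south-west stands lower than my first, and the excess I read is lower than the forecast's.

The flasks give neither: 5.67% in south-west and 5.54% in west.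

    free catalyst + right-handed substrate ⇌ catalyst intermediate B (K = 110 M⁻¹, k = 78.0 M⁻¹ h⁻¹)
    reagent + catalyst intermediate B → free catalyst + right-handed product (k = 1.30 M⁻¹ h⁻¹)
    reagent ⇌ dormant form (K = 0.240, k = 0.0230 h⁻¹)
    free catalyst + impurity → spent catalyst (k = 30000 M⁻¹ h⁻¹)
    free catalyst + left-handed substrate ⇌ catalyst intermediate A (K = 20.0 M⁻¹, k = 400 M⁻¹ h⁻¹)
    reagent + catalyst intermediate A → free catalyst + left-handed product (k = 7.60 M⁻¹ h⁻¹)

South-west holds 16.9% of product against my 16.8%. For west, w gives 2.70 mM, then 2.24 mM, or 8.02%, and the flask holds 8.20%. At the end of south-west, catalyst intermediate B holds 42.9% of the catalyst and catalyst intermediate A 8.06%, with half-lives against charged reagent of 1.3 d and 0.23 d. Share over half-life is 0.324 d⁻¹ for catalyst intermediate B and 0.356 d⁻¹ for catalyst intermediate A.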